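One question stands on this flask, and its charges and equations come first.

substrate 0.20 M; free catalyst 0.40 mM; added ligand 0.25 mM

    substrate + free catalyst → free catalyst + target (k1 = 410 /M/min)
    free catalyst + added ligand ⇌ idle complex (K2 = 31000 /M, k2 = 8100 /M/min)
    free catalyst → spent catalyst (k3 = 1.1 × 10⁻⁵ /min)

- apparent order in free catalyst when 10% of the substrate are converted (percent change of the rate of making target for one percent more free catalyst charged)

- The numbers seem to clash: the equilibrium constant of binding times the added ligand as charged is 7.75, which reads as a free share of 11.4%, yet with 0.25 mM of added ligand against 0.40 mM of catalyst, 37.5% of the catalyst has no partner.
- I clear this up by noting that added ligand is the limiting reagent of binding and is drawn down as it binds: the equilibrium balance gives 0.213 mM of idle complex, which leaves 0.187 mM of free catalyst and 0.0370 mM of added ligand.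
- The settled free share, free catalyst over catalyst charged at binding equilibrium, is therefore 46.7%.
- Binding relaxes near equilibrium with a half-life of 0.334 min, shorter than the 1.01 min the flask takes to reach the conversion asked, so I reckon with binding at equilibrium there, as an approximation.
- At fixed conversion [substrate] is the same, so the rate follows [free catalyst], and at binding equilibrium 85.6% of each extra bit of catalyst stays free; that marginal share over the settled free share gives me an estimated order of 1.83.
- The forecast says 1.8, from 1.65 to 1.95, slightly below my figure, on the grounds that “extra catalyst mostly appears as free catalyst”.
- The simulation gives an order of 1.8, inside the forecast's range, and free catalyst reads 50.5% of the charge at 1.01 min and 46.7% at 15.0 min, against my settled free share of 46.7%. In this flask the relaxation half-life of binding, both directions together, is 0.334 min at 30.0 min, far shorter than the 9.1 min half-life of substrate by step 1 at 7.43 min, and as substrate falls, idle complex holds 53.3% of the catalyst at 15.3 min and 53.3% at 24.4 min.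

The constants used here were drawn at random within sensible limits, and the outcome is calculated.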